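**Plan**

- Numbering: ring C1 (C=O), C2 (allyl), C3, C4 (quaternary C–OMe), C5 (C–OMe), C6; side chain C7 (CH–CH3), C8 (CH2–aryl). C4 is a tertiary carbinol carbon bonded to ring carbon C5, whose enol ether is a masked ketone; this α-ketol in the one ring is the retron of an aldehyde-to-ketone benzoin across C4–C5.
- Retrosynthetic cuts, in order: C5 enol ether and C1 ketone back to a C5 ketone and a C1 silyloxy carbinol; C4–C5 (carbene-catalysed benzoin, opens the ring); C3–C4 (vinyllithium plus Weinreb amide); C2–allyl (anti-allylmagnesiation of an alkynol); C7–C8 (auxiliary-controlled enolate alkylation).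
- Forward: fragment A (C4, C7, C8, aryl) and fragment B (C1–C3, C5, C6, allyl, a (Z)-vinyl iodide) are joined at C3–C4, the C5 aldehyde is unmasked, and the only ring closes at C4–C5. Four further steps methylate and adjust oxidation levels.
- Stereochemistry: C7 from alkylation of the (S)-benzyl oxazolidinone imide; C4 from the chiral triazolylidene in the ring closure; the (Z)-alkene from anti carbomagnesiation/iodination; C1 is a temporary centre set by Ru-catalysed transfer hydrogenation and erased in the last step.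

Key step: step 11

Assumption on the catalyst: the sense of induction of the aminoindanol triazolium salt on this aliphatic substrate cannot be derived with certainty; the (5aS,10bR) salt is written, and its equally available mirror image would be used if a pilot cyclisation shows attack on the other ketone face.

Remark on C1: C1 ends as the ring ketone, so its configuration is free; it is installed as (S) so that every intermediate is a single diastereomer.

Step 1
Reactants: 1 (4S)-4-benzyl-3-propanoyl-1,3-oxazolidin-2-one; 2 3,4-dimethoxybenzyl bromide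
Product: 4 (4S)-4-benzyl-3-[(2R)-3-(3,4-dimethoxyphenyl)-2-methylpropanoyl]-1,3-oxazolidin-2-one, via sodium (Z)-enolate 3 (not isolated)
Conditions: NaHMDS, THF, −78 °C; then 2, −78 → −20 °C
Reagents that add atoms: none
Why: Evans asymmetric alkylation: the chelated sodium (Z)-enolate is alkylated by the reactive benzylic bromide on the face opposite the benzyl group of the auxiliary, which sets C7 as (R).

Step 2
Reactants: 4 (4S)-4-benzyl-3-[(2R)-3-(3,4-dimethoxyphenyl)-2-methylpropanoyl]-1,3-oxazolidin-2-one
Product: 5 (2R)-3-(3,4-dimethoxyphenyl)-N-methoxy-N,2-dimethylpropanamide (fragment A)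
Conditions: MeNH(OMe)·HCl, AlMe3, CH2Cl2, −10 °C → rt
Reagents that add atoms: N,O-dimethylhydroxylamine hydrochloride, CNOC.Cl
Why: Aluminium-amide transamidation of the N-acyl oxazolidinone (Weinreb amide formation) attacks only the exocyclic carbonyl and releases the auxiliary without enolising C7.

Step 3
Reactants: 6 methyl 3,3-dimethoxypropanoate
Product: 7 N,3,3-trimethoxy-N-methylpropanamide
Conditions: MeNH(OMe)·HCl, i-PrMgCl, THF, −20 → 0 °C
Reagents that add atoms: N,O-dimethylhydroxylamine hydrochloride, CNOC.Cl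
Why: Aminolysis of an unhindered methyl ester by the chloromagnesium amide (ester-to-Weinreb-amide conversion) is fast at low temperature, and the acetal is inert to the basic medium.

Step 4
Reactants: 7 N,3,3-trimethoxy-N-methylpropanamide; 8 ethynyl(trimethyl)silane
Product: 10 5,5-dimethoxy-1-(trimethylsilyl)pent-1-yn-3-one, via lithium (trimethylsilyl)acetylide 9 (not isolated)
Conditions: 8, n-BuLi, THF, −78 °C; then 7, −78 → −20 °C
Reagents that add atoms: none
Why: Weinreb ketone synthesis: the acetylide adds once to give a chelated tetrahedral intermediate that collapses only on quench, so neither over-addition nor base-induced loss of methanol from the β-keto acetal should occur.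

Step 5
Reactants: 10 5,5-dimethoxy-1-(trimethylsilyl)pent-1-yn-3-one
Product: 11 (3S)-5,5-dimethoxy-1-(trimethylsilyl)pent-1-yn-3-ol
Conditions: Ru[(S,S)-TsDPEN](p-cymene) (amido complex preformed from RuCl[(S,S)-TsDPEN](p-cymene) and KOH, 2 mol %), i-PrOH, rt
Reagents that add atoms: none
Why: Noyori asymmetric transfer hydrogenation of an alkynyl ketone: the alkyne takes the place of the arene of an aryl ketone in the six-membered hydride-transfer transition state, so the (S,S)-ligand should deliver the (S)-carbinol, the temporary C1 centre.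

Step 6
Reactants: 11 (3S)-5,5-dimethoxy-1-(trimethylsilyl)pent-1-yn-3-ol
Product: 12 (3S)-5,5-dimethoxypent-1-yn-3-ol
Conditions: K2CO3 (cat.), MeOH, rt
Reagents that add atoms: none
Why: Base-catalysed methanolysis of the alkynyl C–Si bond (protodesilylation) leaves the acetal and the carbinol centre untouched.

Step 7
Reactants: 12 (3S)-5,5-dimethoxypent-1-yn-3-ol; 13 allylmagnesium bromide
Product: 15 (3S,4Z)-4-(iodomethylidene)-1,1-dimethoxyhept-6-en-3-ol, via oxamagnesacycle 14 (not isolated)
Conditions: 13 (3 equiv), CuI (10 mol %), Et2O, −10 °C → rt; then I2, THF, −40 → 0 °C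
Reagents that add atoms: iodine, II
Why: Alkoxide-directed anti-carbomagnesiation of a propargylic alcohol: allyl goes to the internal alkyne carbon C2 and magnesium to the terminal C3 on the opposite side, held in a five-membered chelate by the alkoxide, and iodinolysis with retention gives the iodide cis to C1, the (Z)-alkene that later places C4 and C1 on the same side.

Step 8
Reactants: 15 (3S,4Z)-4-(iodomethylidene)-1,1-dimethoxyhept-6-en-3-ol
Product: 16 tert-butyl{[(3S,4Z)-4-(iodomethylidene)-1,1-dimethoxyhept-6-en-3-yl]oxy}diphenylsilane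
Conditions: TBDPSCl, imidazole, DMAP (cat.), DMF, rt → 40 °C
Reagents that add atoms: tert-butyl(chloro)diphenylsilane, CC(C)(C)[Si](Cl)(c1ccccc1)c1ccccc1
Why: Silyl ether formation with the chloride and imidazole avoids silyl triflates, which would activate the dimethyl acetal, and the bulky acid-stable tert-butyldiphenylsilyl group is chosen to survive the two later acid steps and to resist O-to-C silyl migration in the next step.

Step 9
Reactants: 16 tert-butyl{[(3S,4Z)-4-(iodomethylidene)-1,1-dimethoxyhept-6-en-3-yl]oxy}diphenylsilane (fragment B); 5 (2R)-3-(3,4-dimethoxyphenyl)-N-methoxy-N,2-dimethylpropanamide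
Product: 18 (2R,4Z,6S)-6-[(tert-butyldiphenylsilyl)oxy]-1-(3,4-dimethoxyphenyl)-8,8-dimethoxy-2-methyl-5-(prop-2-en-1-yl)oct-4-en-3-one, via vinyllithium 17 (not isolated)
Conditions: t-BuLi (2.05 equiv), Et2O, −78 °C; then 5, −78 → −40 °C
Reagents that add atoms: none
Why: Lithium–iodine exchange keeps the alkene geometry and the vinyllithium acylates once on the Weinreb amide (Weinreb ketone synthesis), the chelated adduct shielding C7 from epimerisation, while ether, low temperature and the bulky silyl group suppress the 1,4 O-to-C silyl shift (retro-Brook rearrangement) open to a cis-γ-silyloxy vinyllithium.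

Step 10
Reactants: 18 (2R,4Z,6S)-6-[(tert-butyldiphenylsilyl)oxy]-1-(3,4-dimethoxyphenyl)-8,8-dimethoxy-2-methyl-5-(prop-2-en-1-yl)oct-4-en-3-one
Product: 19 (3S,4Z,7R)-3-[(tert-butyldiphenylsilyl)oxy]-8-(3,4-dimethoxyphenyl)-7-methyl-6-oxo-4-(prop-2-en-1-yl)oct-4-enal
Conditions: TsOH·H2O (10 mol %), acetone/H2O (10:1), 0 °C → rt
Reagents that add atoms: water, O
Why: Acid-catalysed hydrolysis of a dimethyl acetal (acetal deprotection) is far faster than cleavage of the tert-butyldiphenylsilyl ether, and the mild non-basic medium should leave the (Z)-enone, C7 and the β-silyloxy aldehyde intact.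

Step 11
Reactants: 19 (3S,4Z,7R)-3-[(tert-butyldiphenylsilyl)oxy]-8-(3,4-dimethoxyphenyl)-7-methyl-6-oxo-4-(prop-2-en-1-yl)oct-4-enal
Product: 20 (2S,5S)-5-[(tert-butyldiphenylsilyl)oxy]-2-[(2R)-1-(3,4-dimethoxyphenyl)propan-2-yl]-2-hydroxy-4-(prop-2-en-1-yl)cyclohex-3-en-1-one
Conditions: (5aS,10bR)-2-(pentafluorophenyl)-5a,10b-dihydro-4H,6H-indeno[2,1-b][1,2,4]triazolo[4,3-d][1,4]oxazin-2-ium tetrafluoroborate (15 mol %), Et3N (15 mol %), toluene (0.02 M), rt
Reagents that add atoms: none
Why: The triazolylidene freed by Et3N adds to the C5 aldehyde and proton transfer gives the Breslow intermediate, whose nucleophilic C5 attacks the C4 ketone carbonyl before the tetrahedral adduct expels the carbene and leaves the α-ketol. The closest known reaction type is the enantioselective intramolecular crossed aldehyde–ketone benzoin cyclisation with aminoindanol-derived triazolium salts, which gives six-membered tertiary α-ketols. The ring C1–C6 closes in a 6-exo-trig mode at the carbonyl carbon C4. The new C4 centre is set by the chiral carbene, which has to deliver C5 to the ketone face that gives (4S); the Felkin–Anh preference of the neighbouring C7 centre is expected to be small and to point the other way, so control by the catalyst is indispensable. Chemoselectivity is secured by the substrate: the (Z)-alkene holds C1 and C4 cis, a Stetter addition at C2 would need a four-membered ring, the ketone cannot serve as acyl donor and dilution disfavours aldehyde homo-coupling. A catalytic amount of a weak amine base keeps C7 from epimerising and the β-silyloxy aldehyde from losing silanol by E1cB elimination.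

Step 12
Reactants: 20 (2S,5S)-5-[(tert-butyldiphenylsilyl)oxy]-2-[(2R)-1-(3,4-dimethoxyphenyl)propan-2-yl]-2-hydroxy-4-(prop-2-en-1-yl)cyclohex-3-en-1-one
Product: 21 (2S,5S)-5-[(tert-butyldiphenylsilyl)oxy]-2-[(2R)-1-(3,4-dimethoxyphenyl)propan-2-yl]-2-methoxy-4-(prop-2-en-1-yl)cyclohex-3-en-1-one
Conditions: MeOTf, 2,6-di-tert-butyl-4-methylpyridine, CH2Cl2, rt → 40 °C
Reagents that add atoms: methyl trifluoromethanesulfonate, COS(=O)(=O)C(F)(F)F
Why: Electrophilic O-methylation of a hindered tertiary alcohol with methyl triflate and a non-nucleophilic pyridine base never forms an alkoxide or enolate, which avoids α-ketol rearrangement, retro-benzoin cleavage and E1cB loss of the β-silyloxy group.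

Step 13
Reactants: 21 (2S,5S)-5-[(tert-butyldiphenylsilyl)oxy]-2-[(2R)-1-(3,4-dimethoxyphenyl)propan-2-yl]-2-methoxy-4-(prop-2-en-1-yl)cyclohex-3-en-1-one
Product: 22 tert-butyl({(1S,4S)-4-[(2R)-1-(3,4-dimethoxyphenyl)propan-2-yl]-4,5,5-trimethoxy-2-(prop-2-en-1-yl)cyclohex-2-en-1-yl}oxy)diphenylsilane
Conditions: HC(OMe)3, MeOH, CSA (20 mol %), rt → 40 °C
Reagents that add atoms: trimethyl orthoformate, COC(OC)OC; methanol, CO
Why: Acid-catalysed ketalisation driven by the orthoformate as water scavenger should convert the electrophilic α-methoxy cyclohexanone into its dimethyl ketal while the tert-butyldiphenylsilyl ether, the tertiary methyl ether and the alkenes tolerate the mild acid.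

Step 14
Reactants: 22 tert-butyl({(1S,4S)-4-[(2R)-1-(3,4-dimethoxyphenyl)propan-2-yl]-4,5,5-trimethoxy-2-(prop-2-en-1-yl)cyclohex-2-en-1-yl}oxy)diphenylsilane
Product: 23 (1S,4S)-4-[(2R)-1-(3,4-dimethoxyphenyl)propan-2-yl]-4,5,5-trimethoxy-2-(prop-2-en-1-yl)cyclohex-2-en-1-ol
Conditions: TBAF, THF, rt
Reagents that add atoms: none
Why: Fluoride-mediated desilylation is safe at this stage because no carbonyl group is present, so neither β-elimination nor retro-aldol cleavage can intervene, and the ketal, ethers and alkenes are inert to fluoride.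

Step 15
Reactants: 23 (1S,4S)-4-[(2R)-1-(3,4-dimethoxyphenyl)propan-2-yl]-4,5,5-trimethoxy-2-(prop-2-en-1-yl)cyclohex-2-en-1-ol
Product: 25 (4S)-4-[(2R)-1-(3,4-dimethoxyphenyl)propan-2-yl]-4,5-dimethoxy-2-(prop-2-en-1-yl)cyclohexa-2,5-dien-1-one, via β-keto ketal 24 (not isolated)
Conditions: DMP, NaHCO3, CH2Cl2, 0 °C → rt; filter; then DBU (cat.), CH2Cl2, rt
Reagents that add atoms: none
Why: Dess–Martin oxidation of the secondary allylic alcohol gives the β-keto ketal, and base-mediated E1cB loss of methanol (β-alkoxy elimination to a vinylogous ester) can only occur between C6, the sole acidic position, and C5, the sole β-carbon with a leaving group, so the enol ether double bond is placed at C5=C6 without a regiochemical choice.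

**Compound list**

1 | (4S)-4-benzyl-3-propanoyl-1,3-oxazolidin-2-one | CCC(=O)N1[C@@H](Cc2ccccc2)COC1=O | starting material
2 | 3,4-dimethoxybenzyl bromide | COc1ccc(CBr)cc1OC | starting material
3 | sodium (Z)-enolate of 1 | C/C=C(\[O-])N1[C@@H](Cc2ccccc2)COC1=O.[Na+] | intermediate (not isolated)
4 | (4S)-4-benzyl-3-[(2R)-3-(3,4-dimethoxyphenyl)-2-methylpropanoyl]-1,3-oxazolidin-2-one | C[C@H](Cc1ccc(OC)c(OC)c1)C(=O)N1[C@@H](Cc2ccccc2)COC1=O | intermediate
5 | (2R)-3-(3,4-dimethoxyphenyl)-N-methoxy-N,2-dimethylpropanamide | C[C@H](Cc1ccc(OC)c(OC)c1)C(=O)N(C)OC | intermediate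
6 | methyl 3,3-dimethoxypropanoate | COC(=O)CC(OC)OC | starting material
7 | N,3,3-trimethoxy-N-methylpropanamide | CON(C)C(=O)CC(OC)OC | intermediate
8 | ethynyl(trimethyl)silane | C#C[Si](C)(C)C | starting material
9 | lithium (trimethylsilyl)acetylide | [Li]C#C[Si](C)(C)C | intermediate (not isolated)
10 | 5,5-dimethoxy-1-(trimethylsilyl)pent-1-yn-3-one | COC(OC)CC(=O)C#C[Si](C)(C)C | intermediate
11 | (3S)-5,5-dimethoxy-1-(trimethylsilyl)pent-1-yn-3-ol | COC(OC)C[C@H](O)C#C[Si](C)(C)C | intermediate
12 | (3S)-5,5-dimethoxypent-1-yn-3-ol | COC(OC)C[C@H](O)C#C | intermediate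
13 | allylmagnesium bromide | C=CC[Mg]Br | starting material
14 | oxamagnesacycle (2,5-dihydro-1,2-oxamagnesole with allyl on C2 and magnesium on C3, cis to C1) | C=CCC1=C[Mg]O[C@H]1CC(OC)OC | intermediate (not isolated)
15 | (3S,4Z)-4-(iodomethylidene)-1,1-dimethoxyhept-6-en-3-ol | I/C=C(/CC=C)[C@@H](O)CC(OC)OC | intermediate
16 | tert-butyl{[(3S,4Z)-4-(iodomethylidene)-1,1-dimethoxyhept-6-en-3-yl]oxy}diphenylsilane | I/C=C(/CC=C)[C@@H](O[Si](c1ccccc1)(c1ccccc1)C(C)(C)C)CC(OC)OC | intermediate
17 | vinyllithium from 16 (lithium in place of iodine, cis to the silyloxy-bearing carbon) | [Li]/C=C(/CC=C)[C@@H](O[Si](c1ccccc1)(c1ccccc1)C(C)(C)C)CC(OC)OC | intermediate (not isolated)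
18 | (2R,4Z,6S)-6-[(tert-butyldiphenylsilyl)oxy]-1-(3,4-dimethoxyphenyl)-8,8-dimethoxy-2-methyl-5-(prop-2-en-1-yl)oct-4-en-3-one | C=CC/C(=C/C(=O)[C@H](C)Cc1ccc(OC)c(OC)c1)[C@H](CC(OC)OC)O[Si](c1ccccc1)(c1ccccc1)C(C)(C)C | intermediate
19 | (3S,4Z,7R)-3-[(tert-butyldiphenylsilyl)oxy]-8-(3,4-dimethoxyphenyl)-7-methyl-6-oxo-4-(prop-2-en-1-yl)oct-4-enal | C=CC/C(=C/C(=O)[C@H](C)Cc1ccc(OC)c(OC)c1)[C@H](CC=O)O[Si](c1ccccc1)(c1ccccc1)C(C)(C)C | intermediate (precursor of the key step)
20 | (2S,5S)-5-[(tert-butyldiphenylsilyl)oxy]-2-[(2R)-1-(3,4-dimethoxyphenyl)propan-2-yl]-2-hydroxy-4-(prop-2-en-1-yl)cyclohex-3-en-1-one | C=CCC1=C[C@@](O)([C@H](C)Cc2ccc(OC)c(OC)c2)C(=O)C[C@@H]1O[Si](c1ccccc1)(c1ccccc1)C(C)(C)C | intermediate (product of the key step)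
21 | (2S,5S)-5-[(tert-butyldiphenylsilyl)oxy]-2-[(2R)-1-(3,4-dimethoxyphenyl)propan-2-yl]-2-methoxy-4-(prop-2-en-1-yl)cyclohex-3-en-1-one | C=CCC1=C[C@@](OC)([C@H](C)Cc2ccc(OC)c(OC)c2)C(=O)C[C@@H]1O[Si](c1ccccc1)(c1ccccc1)C(C)(C)C | intermediate
22 | tert-butyl({(1S,4S)-4-[(2R)-1-(3,4-dimethoxyphenyl)propan-2-yl]-4,5,5-trimethoxy-2-(prop-2-en-1-yl)cyclohex-2-en-1-yl}oxy)diphenylsilane | C=CCC1=C[C@@](OC)([C@H](C)Cc2ccc(OC)c(OC)c2)C(OC)(OC)C[C@@H]1O[Si](c1ccccc1)(c1ccccc1)C(C)(C)C | intermediate
23 | (1S,4S)-4-[(2R)-1-(3,4-dimethoxyphenyl)propan-2-yl]-4,5,5-trimethoxy-2-(prop-2-en-1-yl)cyclohex-2-en-1-ol | C=CCC1=C[C@@](OC)([C@H](C)Cc2ccc(OC)c(OC)c2)C(OC)(OC)C[C@@H]1O | intermediate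
24 | (4S)-4-[(2R)-1-(3,4-dimethoxyphenyl)propan-2-yl]-4,5,5-trimethoxy-2-(prop-2-en-1-yl)cyclohex-2-en-1-one | C=CCC1=C[C@@](OC)([C@H](C)Cc2ccc(OC)c(OC)c2)C(OC)(OC)CC1=O | intermediate (not isolated)
25 | (4S)-4-[(2R)-1-(3,4-dimethoxyphenyl)propan-2-yl]-4,5-dimethoxy-2-(prop-2-en-1-yl)cyclohexa-2,5-dien-1-one | C=CCC1=C[C@@](OC)([C@H](C)Cc2ccc(OC)c(OC)c2)C(OC)=CC1=O | target

**Count**

Total steps: 15. Longest linear sequence: 13 steps (steps 3–15, from methyl 3,3-dimethoxypropanoate); fragment A joins after 2 steps.

**Steps most likely to fail**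

Step 11. The 1,2-addition of the Breslow intermediate to the conjugated, α-branched ketone may be slow, which gives time for E1cB loss of silanol from the β-silyloxy aldehyde. The catalyst may also fail to override the bias of the C7 centre, giving poor facial selectivity at C4. Fallback: setting out from 19, a ketyl–carbonyl pinacol cyclisation with SmI2 (THF, −78 °C) would close the same C4–C5 bond at the diol oxidation level and give the ring 4,5-diol F1 (C5 carbinol configuration immaterial; C4 epimers are diastereomers and separable). Parikh–Doering oxidation of the secondary C5 hydroxyl alone would then give the α-ketol, and the route is rejoined at 20.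

Step 12. The tertiary C4 hydroxyl, flanked by a ketone, a branched alkyl group and a ring alkene, may be methylated too slowly. Forcing conditions invite migration of a C4 substituent to C5 (α-ketol rearrangement) or loss of the silyloxy group through enolisation. Fallback: setting out from 20, the ketone is ketalised first (HC(OMe)3, MeOH, CSA) to the C4-hydroxy C5 dimethyl ketal F2. This compound has no carbonyl group and therefore tolerates Williamson methylation of its potassium alkoxide (KH, MeI, THF, 0 °C). The route is rejoined at 22, with the order of methylation and ketalisation exchanged.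

Step 13. Ketalisation at C5 next to the fully substituted C4 may stall, or prolonged acid treatment may eliminate the β-silyloxy group through the enol. Fallback: setting out from 21, the silyl group is removed with HF·pyridine to give the C1-hydroxy C5 ketone F3, which is oxidised with Dess–Martin periodinane to the enolised ring 1,5-dione F4. Acid-catalysed methanolysis under equilibrating conditions (HC(OMe)3, MeOH, TsOH) would convert this into its vinylogous methyl ester. The cross-conjugated 2,5-dienone is expected to be the more stable regioisomer, and any linear 2,4-dienone isomer would be returned to the same equilibrium. The route is rejoined at 25.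

Further compounds
F1 | step 11 | (C4S)-ring 4,5-diol: C4 tertiary carbinol, C5 secondary carbinol (configuration open), C1 tert-butyldiphenylsilyl ether | C=CCC1=C[C@@](O)([C@H](C)Cc2ccc(OC)c(OC)c2)C(O)C[C@@H]1O[Si](c1ccccc1)(c1ccccc1)C(C)(C)C
F2 | step 12 | C4-hydroxy C5 dimethyl ketal, C1 tert-butyldiphenylsilyl ether | C=CCC1=C[C@@](O)([C@H](C)Cc2ccc(OC)c(OC)c2)C(OC)(OC)C[C@@H]1O[Si](c1ccccc1)(c1ccccc1)C(C)(C)C
F3 | step 13 | (2S,5S)-2-[(2R)-1-(3,4-dimethoxyphenyl)propan-2-yl]-5-hydroxy-2-methoxy-4-(prop-2-en-1-yl)cyclohex-3-en-1-one | C=CCC1=C[C@@](OC)([C@H](C)Cc2ccc(OC)c(OC)c2)C(=O)C[C@@H]1O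
F4 | step 13 | (4S)-4-[(2R)-1-(3,4-dimethoxyphenyl)propan-2-yl]-4-methoxy-6-(prop-2-en-1-yl)cyclohex-5-ene-1,3-dione (enolised) | C=CCC1=C[C@@](OC)([C@H](C)Cc2ccc(OC)c(OC)c2)C(=O)CC1=O
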